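**Retrosynthetic overview**
1. C3–acetyl bond: made last, by O-acetylation and O→C acetyl shift on the finished N-enoyl tetramic acid. This mirrors the late acetyl transfer presumed in nature.
2. The only ring (pyrrolidine-2,4-dione) is opened at N1–C2, not at C3–C4. The already acylated nitrogen closes on an acylketene, which stands in for the carrier-bound β-keto thioester.
3. C3–C4 bond: crossed Claisen condensation of an acetate enolate (malonyl extender equivalent) on N-enoyl-D-leucine methyl ester.
4. N–acyl bond: made first, from (E)-dodec-2-enoic acid and D-leucine methyl ester. C5 (R) is bought with D-leucine.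
5. Order: amide, then chain extension, then one flask for ring closure followed by acetyl shift.

Assumption: (E)-dodec-2-enoic acid and D-leucine methyl ester hydrochloride are bought as catalogue chemicals, and the target is drawn as its 4-hydroxy enol tautomer, which equilibrates with the other tricarbonyl tautomers.

**Step 1**
Reactants: 1 D-leucine methyl ester hydrochloride; 2 (E)-dodec-2-enoic acid
Product: 3 methyl (2R)-2-[(E)-dodec-2-enoylamino]-4-methylpentanoate
Conditions: N-ethyl-N'-(3-dimethylaminopropyl)carbodiimide hydrochloride (EDC·HCl, 1.2 equiv), 1-hydroxybenzotriazole (0.2 equiv), Et3N (2.2 equiv), CH2Cl2, 0 °C → rt, 12 h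
Reagents that add atoms: none
Why: Carbodiimide amide coupling in which the acid carries no stereocentre and the amine partner cannot form an oxazolone, so the (R) centre bought with D-leucine and the E alkene are carried over unchanged.

**Step 2**
Reactants: 3 methyl (2R)-2-[(E)-dodec-2-enoylamino]-4-methylpentanoate; 4 tert-butyl acetate
Product: 6 tert-butyl (4R)-4-[(E)-dodec-2-enoylamino]-6-methyl-3-oxoheptanoate, via lithium enolate 5 (not isolated)
Conditions: 4 (3.7 equiv), LiN(iPr)2 (3.5 equiv), THF, −78 °C, 45 min; then 3 in THF, −78 → −45 °C, 2 h; AcOH (4 equiv) in THF at −78 °C, then aqueous work-up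
Reagents that add atoms: lithium diisopropylamide, [Li+].CC(C)[N-]C(C)C (its lithium is held in 5 only; no atom of it stays in 6)
Why: Crossed Claisen condensation in which the first equivalent of 5 (kept free of excess amide base) removes the amide N–H, the resulting amidate shuts down 1,4-addition and γ-deprotonation of the enoyl group and shields the α-C–H, the second equivalent adds to the methyl ester, and the third holds 6 as its enolate, so the (R) centre stays intact until the cold acidic quench.

**Step 3 (key step)**
Reactants: 6 tert-butyl (4R)-4-[(E)-dodec-2-enoylamino]-6-methyl-3-oxoheptanoate; 7 acetyl chloride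
Product: 11 reutericyclin C [(5R)-3-acetyl-1-[(2E)-dodec-2-enoyl]-4-hydroxy-5-(2-methylpropyl)-1,5-dihydro-2H-pyrrol-2-one], via acylketene 8 (not isolated), via N-enoyl tetramic acid 9 (not isolated), via enol acetate 10 (not isolated)
Conditions: PhMe (0.02 M), reflux with slow distillation of t-BuOH/PhMe down to ca. 0.1 M, 3–5 h; cool to 0 °C; Et3N (2.2 equiv), 7 (1.1 equiv), 30 min; 4-dimethylaminopyridine (0.2 equiv), rt, 6–12 h; cold 1 M HCl wash
Reagents that add atoms: none
Why: Proposed new method: heating the tert-butyl β-keto ester expels t-BuOH through a six-membered pseudopericyclic transition state to give acylketene 8 (the known basis of transacetoacetylation with tert-butyl acetoacetate), whose in-plane electrophilic ketene carbon is captured in a five-membered closure by the neighbouring enamide N–H just as carbamate N–H groups capture the acylketenes released from aminoacyl Meldrum's acids (closest known reaction type: thermal acylketene lactamisation), so N1–C2 closes under neutral conditions that do not touch the C5–H bond and the (R) centre is retained, after which O-acetylation and 4-dimethylaminopyridine-catalysed O→C acetyl migration (Fries-type acyl shift known for 4-O-acyl tetramic and tetronic acids) put the acetyl group on C3, where the product rests as its stabilised enolate salt until the acid wash.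

**Compound list**
1 | D-leucine methyl ester hydrochloride, methyl (2R)-2-amino-4-methylpentanoate hydrochloride | Cl.COC(=O)[C@H](N)CC(C)C | starting material
2 | (E)-dodec-2-enoic acid | CCCCCCCCC/C=C/C(=O)O | starting material
3 | methyl (2R)-2-[(E)-dodec-2-enoylamino]-4-methylpentanoate | CCCCCCCCC/C=C/C(=O)N[C@H](CC(C)C)C(=O)OC | intermediate
4 | tert-butyl acetate | CC(=O)OC(C)(C)C | starting material
5 | lithium enolate of tert-butyl acetate (not isolated) | [Li+].C=C([O-])OC(C)(C)C | intermediate
6 | tert-butyl (4R)-4-[(E)-dodec-2-enoylamino]-6-methyl-3-oxoheptanoate | CCCCCCCCC/C=C/C(=O)N[C@H](CC(C)C)C(=O)CC(=O)OC(C)(C)C | intermediate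
7 | acetyl chloride | CC(=O)Cl | starting material
8 | acylketene, (E)-N-[(4R)-6-methyl-1,3-dioxohept-1-en-4-yl]dodec-2-enamide (not isolated) | CCCCCCCCC/C=C/C(=O)N[C@H](CC(C)C)C(=O)C=C=O | intermediate
9 | (5R)-1-[(E)-dodec-2-enoyl]-5-(2-methylpropyl)pyrrolidine-2,4-dione (not isolated) | CCCCCCCCC/C=C/C(=O)N1C(=O)CC(=O)[C@H]1CC(C)C | intermediate
10 | (5R)-4-acetoxy-1-[(E)-dodec-2-enoyl]-5-(2-methylpropyl)-1,5-dihydro-2H-pyrrol-2-one (not isolated) | CCCCCCCCC/C=C/C(=O)N1C(=O)C=C(OC(C)=O)[C@H]1CC(C)C | intermediate
11 | reutericyclin C, (5R)-3-acetyl-1-[(2E)-dodec-2-enoyl]-4-hydroxy-5-(2-methylpropyl)-1,5-dihydro-2H-pyrrol-2-one | CCCCCCCCC/C=C/C(=O)N1C(=O)C(C(C)=O)=C(O)[C@H]1CC(C)C | target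

**Total step count:** 3. **Longest linear sequence:** 3 (1 → 3 → 6 → 11).

**Steps most likely to fail, in order of risk**

Step 3 is the riskiest.
- A secondary enamide N–H is a weak nucleophile.
- Several hours at 110 °C may erode the ee of 9 or divert 6 into ester cleavage and decarboxylation.
- Tetramic acid 9 can self-condense.
- The ee should be measured on 11 by chiral HPLC, and 11 should be purified on acid-washed silica or reversed phase because it binds metal ions.

The fallback sets out from 6 and comes back at 9. It replaces thermal ketene release by chemical dehydration in the cold. The tert-butyl ester of 6 is cleaved with CF3CO2H in CH2Cl2 at 0 °C to (4R)-4-[(E)-dodec-2-enoylamino]-6-methyl-3-oxoheptanoic acid F1. The solution is stripped cold, and the acid is treated at once with EDC·HCl in CH2Cl2 at −10 °C → rt. The O-acylisourea of a β-keto acid eliminates to acylketene 8 below room temperature, so closure to 9 needs no heat. Compound 9 is then isolated, checked for ee, and taken through the acetylation half of step 3 to 11.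

Step 2 is next.
- Enolate 5 may add 1,4 to the enoyl group or deconjugate it.
- The amidate may make the neighbouring ester too sluggish.
- Any free LiN(iPr)2 could remove the α-proton.

The fallback sets out from 1 and comes back at 6. It extends the chain before the enoyl group is present.
- Compound 1 is protected with benzyl chloroformate and NaHCO3 (EtOAc/water) to methyl (2R)-2-(benzyloxycarbonylamino)-4-methylpentanoate F2.
- This ester undergoes the same Claisen condensation with enolate 5, which is well behaved for carbamate-protected amino esters. The product is tert-butyl (4R)-4-(benzyloxycarbonylamino)-6-methyl-3-oxoheptanoate F3.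
- Hydrogenolysis (H2, 1 atm, Pd/C with 10 wt% palladium on carbon, 1.0 equiv HCl, EtOAc) gives tert-butyl (4R)-4-amino-6-methyl-3-oxoheptanoate hydrochloride F4. It is kept as the salt so that it neither lactamises nor dimerises.
- This salt is coupled with 2 under the conditions of step 1, with N-methylmorpholine in place of Et3N at 0 °C, to give 6.

Step 1 is the least risky.
- Commercial 2 may carry Z or β,γ-isomers that follow through to the end.
- The free amine may add in aza-Michael fashion to the activated enoate.

The fallback sets out from 1 and comes back at 3. It builds the alkene after the amide. Compound 1 is coupled with diethylphosphonoacetic acid (EDC·HCl, Et3N, CH2Cl2) to methyl (2R)-2-[2-(diethoxyphosphoryl)acetamido]-4-methylpentanoate F5. A Horner–Wadsworth–Emmons olefination with decanal under LiCl and iPr2NEt in MeCN at rt then gives 3, with the E geometry set in the flask.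

**Further compounds**
F1 | step 3 | (4R)-4-[(E)-dodec-2-enoylamino]-6-methyl-3-oxoheptanoic acid | CCCCCCCCC/C=C/C(=O)N[C@H](CC(C)C)C(=O)CC(=O)O
F2 | step 2 | methyl (2R)-2-(benzyloxycarbonylamino)-4-methylpentanoate | COC(=O)[C@H](NC(=O)OCc1ccccc1)CC(C)C
F3 | step 2 | tert-butyl (4R)-4-(benzyloxycarbonylamino)-6-methyl-3-oxoheptanoate | O=C(OCc1ccccc1)N[C@H](CC(C)C)C(=O)CC(=O)OC(C)(C)C
F4 | step 2 | tert-butyl (4R)-4-amino-6-methyl-3-oxoheptanoate hydrochloride | Cl.N[C@H](CC(C)C)C(=O)CC(=O)OC(C)(C)C
F5 | step 1 | methyl (2R)-2-[2-(diethoxyphosphoryl)acetamido]-4-methylpentanoate | CCOP(=O)(OCC)CC(=O)N[C@H](CC(C)C)C(=O)OC
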